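**Retrosynthetic overview** (decalin numbering: ring A = C1 ketone, C2 enol carbon, C3, quaternary C4, C4a, C8a; ring B = C4a, C5, C6, C7, C8, C8a; C9 = side-chain ketone on C4; C1′ = attachment carbon of the octan-2-yl group)
1. Feature: in ring A the C1 ketone has C4a as its β carbon and C2 as its α′ carbon, and C3 is an sp2 CH next to quaternary C4. This C1/C3 1,5-dicarbonyl pattern is the retron of a Michael–aldol annulation of a C3–C4 donor onto a ring B enone.
2. Ring B first: enone 14 from p-benzoquinone monoketal 1. Asymmetric conjugate methylation sets C7, two carbonyl reductions (the second corrected by Mitsunobu inversion) set C5 and C8, and iodination plus acylation add C1–C2. Singlet-oxygen and enolate-methylation routes are avoided because they place the C7 methyl anti to the oxygens.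
3. Ring A second: 14 + formyl thioester 17 → 19, forming C4–C4a and C2=C3.
4. End game: thioester → 3-hydroxypropanoyl; PMB off; Mitsunobu ether with (R,E)-oct-2-en-4-ol and Claisen transfer to C3 set C1′; hydrogenation; desilylation.

Key step: step 13

Assumption: the sense of induction of the amine–thiourea catalyst at C4 cannot be derived from the structures, so the route is written with the (1R,2R) catalyst and its enantiomer is taken if that proves to be the matched one; the target is treated as the open hydroxy ketone drawn, with which any C5–O/C9 hemiketal would equilibrate.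

**Step 1**
Reactants: 1 4,4-dimethoxycyclohexa-2,5-dien-1-one
Product: 2 (5S)-4,4-dimethoxy-5-methylcyclohex-2-en-1-one
Conditions: Me2Zn, Cu(OTf)2 (2 mol %), (R)-BINOL/bis[(S)-1-phenylethyl]amine phosphoramidite (4 mol %), toluene, −25 °C
Reagents that add atoms: dimethylzinc, SMILES C[Zn]C
Why: Copper–phosphoramidite-catalysed asymmetric conjugate addition of a dialkylzinc to a benzoquinone monoketal should desymmetrise the two enone arms and set the methyl-bearing centre (later C7); the (R,S,S) ligand is expected to give 5S by analogy with the facial sense on cyclohexenone.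

**Step 2**
Reactants: 2 (5S)-4,4-dimethoxy-5-methylcyclohex-2-en-1-one
Product: 3 (1R,5S)-4,4-dimethoxy-5-methylcyclohex-2-en-1-ol
Conditions: NaBH4, CeCl3·7H2O, MeOH, −78 °C; NaHCO3 work-up
Reagents that add atoms: none
Why: Luche 1,2-reduction; hydride should arrive anti to the C5 methyl in either half-chair, giving the 1,5-cis alcohol (later C5–O cis to the C7 methyl).

**Step 3**
Reactants: 3 (1R,5S)-4,4-dimethoxy-5-methylcyclohex-2-en-1-ol
Product: 4 tert-butyl{[(1R,5S)-4,4-dimethoxy-5-methylcyclohex-2-en-1-yl]oxy}dimethylsilane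
Conditions: TBSCl, imidazole, DMF, rt
Reagents that add atoms: tert-butyldimethylsilyl chloride, SMILES CC(C)(C)[Si](C)(C)Cl
Why: Standard silylation of a secondary allylic alcohol under basic conditions that leave the acid-labile ketal intact.

**Step 4**
Reactants: 4 tert-butyl{[(1R,5S)-4,4-dimethoxy-5-methylcyclohex-2-en-1-yl]oxy}dimethylsilane
Product: 5 (4R,6S)-4-[(tert-butyldimethylsilyl)oxy]-6-methylcyclohex-2-en-1-one
Conditions: PPTS (cat.), acetone/H2O, rt
Reagents that add atoms: water, SMILES O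
Why: Acetal hydrolysis of an allylic dimethyl ketal is fast under mild acid, which should spare the silyl ether and the now α-methyl centre, and transposes the enone so that the methyl is α′ and the silyloxy group γ (cis).

**Step 5**
Reactants: 5 (4R,6S)-4-[(tert-butyldimethylsilyl)oxy]-6-methylcyclohex-2-en-1-one
Product: 6 (4R,6S)-4-[(tert-butyldimethylsilyl)oxy]-2-iodo-6-methylcyclohex-2-en-1-one
Conditions: I2, pyridine, CH2Cl2, 0 °C → rt
Reagents that add atoms: iodine, SMILES II
Why: α-Iodination of an enone by pyridine conjugate addition, iodination of the enolate and elimination; well known for 4-silyloxycyclohexenones.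

**Step 6**
Reactants: 6 (4R,6S)-4-[(tert-butyldimethylsilyl)oxy]-2-iodo-6-methylcyclohex-2-en-1-one
Product: 7 (1R,4R,6S)-4-[(tert-butyldimethylsilyl)oxy]-2-iodo-6-methylcyclohex-2-en-1-ol
Conditions: NaBH4, CeCl3·7H2O, MeOH, −78 °C
Reagents that add atoms: none
Why: Luche reduction; axial attack on the di-equatorial half-chair should give the pseudo-equatorial alcohol trans to the methyl, i.e. the C8 epimer that step 7 inverts.

**Step 7**
Reactants: 7 (1R,4R,6S)-4-[(tert-butyldimethylsilyl)oxy]-2-iodo-6-methylcyclohex-2-en-1-ol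
Product: 8 (1S,4R,6S)-4-[(tert-butyldimethylsilyl)oxy]-2-iodo-6-methylcyclohex-2-en-1-yl 4-nitrobenzoate
Conditions: 4-O2NC6H4CO2H, PPh3, DIAD, THF, 0 °C → rt
Reagents that add atoms: 4-nitrobenzoic acid, SMILES OC(=O)c1ccc(cc1)[N+](=O)[O-]
Why: Mitsunobu inversion (SN2 by the carboxylate; SN2′ is blocked by the iodo-substituted alkene carbon) should give the all-cis arrangement of C5–O, C7–CH3 and C8–O.

**Step 8**
Reactants: 8 (1S,4R,6S)-4-[(tert-butyldimethylsilyl)oxy]-2-iodo-6-methylcyclohex-2-en-1-yl 4-nitrobenzoate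
Product: 9 (1S,4R,6S)-4-[(tert-butyldimethylsilyl)oxy]-2-iodo-6-methylcyclohex-2-en-1-ol
Conditions: K2CO3, MeOH, 0 °C → rt
Reagents that add atoms: none
Why: Transesterification of the activated 4-nitrobenzoate by methoxide with acyl–oxygen cleavage, so the inverted carbinol configuration is kept.

**Step 9**
Reactants: 9 (1S,4R,6S)-4-[(tert-butyldimethylsilyl)oxy]-2-iodo-6-methylcyclohex-2-en-1-ol
Product: 10 (3R,5S,6S)-3,6-bis[(tert-butyldimethylsilyl)oxy]-1-iodo-5-methylcyclohex-1-ene
Conditions: TBSOTf, 2,6-lutidine, CH2Cl2, −78 → 0 °C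
Reagents that add atoms: tert-butyldimethylsilyl triflate, SMILES CC(C)(C)[Si](C)(C)OS(=O)(=O)C(F)(F)F
Why: Silylation with the silyl triflate is the standard answer to a hindered pseudo-axial allylic alcohol.

**Step 10**
Reactants: 11 2-chloro-N-methoxy-N-methylacetamide; 12 4-methoxybenzyl alcohol
Product: 13 N-methoxy-2-[(4-methoxybenzyl)oxy]-N-methylacetamide
Conditions: NaH, THF, 0 °C → rt
Reagents that add atoms: none
Why: Williamson ether synthesis; the alkoxide displaces the activated α-chloride of the amide.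

**Step 11**
Reactants: 10 (3R,5S,6S)-3,6-bis[(tert-butyldimethylsilyl)oxy]-1-iodo-5-methylcyclohex-1-ene; 13 N-methoxy-2-[(4-methoxybenzyl)oxy]-N-methylacetamide
Product: 14 1-[(3R,5S,6S)-3,6-bis[(tert-butyldimethylsilyl)oxy]-5-methylcyclohex-1-en-1-yl]-2-[(4-methoxybenzyl)oxy]ethan-1-one (ring B enone)
Conditions: t-BuLi (2 equiv), Et2O, −78 °C; then 13, −78 → 0 °C; aq. NH4Cl
Reagents that add atoms: none
Why: Iodine–lithium exchange and Weinreb ketone synthesis; the chelated tetrahedral intermediate stops at the ketone, and the vinyllithium is trans to the C5 oxygen across the double bond, so no silyl migration is expected.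

**Step 12**
Reactants: 15 S-ethyl propanethioate; 16 ethyl formate
Product: 17 S-ethyl 2-methyl-3-oxopropanethioate (enolised formyl thioester, drawn as the Z-enol)
Conditions: LDA, THF, −78 °C; then HCO2Et; AcOH quench at −78 °C
Reagents that add atoms: none
Why: Crossed Claisen condensation (C-formylation) of the thioester lithium enolate; the product is held as its stabilised enolate until the cold acidic quench.

**Step 13**
Reactants: 14 ring B enone; 17 S-ethyl 2-methyl-3-oxopropanethioate
Product: 19 S-ethyl (4R,4aS,5R,7S,8S,8aR)-5,8-bis[(tert-butyldimethylsilyl)oxy]-2-[(4-methoxybenzyl)oxy]-4,7-dimethyl-1-oxo-1,4,4a,5,6,7,8,8a-octahydronaphthalene-4-carbothioate, via keto-aldehyde Michael adduct 18 (not isolated)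
Conditions: 17 (2 equiv), 1-[3,5-bis(trifluoromethyl)phenyl]-3-[(1R,2R)-2-(dimethylamino)cyclohexyl]thiourea (10–20 mol %), toluene, rt; then pyrrolidine/AcOH (30 mol % each), rt → 40 °C
Reagents that add atoms: none
Why: Proposed new method: the tertiary amine of the catalyst deprotonates the enolised formyl thioester while the thiourea binds the enone carbonyl, the enolate adds through C4 to C4a and the C8a enol is protonated; pyrrolidinium acetate then forms the C1 enamine towards C2, which attacks the C3 aldehyde and loses water to give the C2=C3 enol ether (closest known types: amine–thiourea Michael additions of α-branched 1,3-dicarbonyl donors to enones that create quaternary carbons, and Robinson annulation of 2-substituted 1,3-dicarbonyls with 1-acylcyclohexenes). Ring A closes by a 6-(enolexo)-exo-trig aldol condensation, the only closure open to the adduct because C8a could reach C3 only through a four-membered ring. C4a should be set by the substrate, since both silyloxy groups (C5, C8) lie on the β face and the donor must come from the α face; C4 is set by the catalyst through the enolate face (the uncertain element); C8a is set by equilibration of the α-keto centre to the trans ring fusion. The step needs Michael addition and condensation without loss of the C8 silyloxy group from the C8a enolate, which the weakly basic amine and buffered pyrrolidinium acetate should secure.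

**Step 14**
Reactants: 19 decalin thioester
Product: 20 (4R,4aS,5R,7S,8S,8aR)-4-acryloyl-5,8-bis[(tert-butyldimethylsilyl)oxy]-2-[(4-methoxybenzyl)oxy]-4,7-dimethyl-4a,5,6,7,8,8a-hexahydronaphthalen-1(4H)-one
Conditions: CH2=CHZnBr (THF solution), PdCl2(PPh3)2 (10 mol %), THF/toluene, rt
Reagents that add atoms: vinylzinc bromide, SMILES C=C[Zn]Br
Why: Fukuyama coupling; palladium inserts into the acyl–sulfur bond and the alkenylzinc transfers the vinyl group, while ketones, silyl ethers and the enol ether do not react with organozinc halides.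

**Step 15**
Reactants: 20 vinyl ketone
Product: 22 (4R,4aS,5R,7S,8S,8aR)-5,8-bis[(tert-butyldimethylsilyl)oxy]-4-(3-hydroxypropanoyl)-2-[(4-methoxybenzyl)oxy]-4,7-dimethyl-4a,5,6,7,8,8a-hexahydronaphthalen-1(4H)-one, via pinacol boronate 21 (not isolated)
Conditions: B2pin2, CuCl (5 mol %), DPEphos (5 mol %), NaOtBu (10 mol %), MeOH (2 equiv), THF, rt; then NaBO3·4H2O, THF/H2O, rt
Reagents that add atoms: sodium perborate, SMILES [Na+].[O-]OB=O (hydroxyl oxygen of 22); bis(pinacolato)diboron, SMILES CC1(C)OB(OC1(C)C)B1OC(C)(C)C(C)(C)O1 (boron of 21)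
Why: Copper-catalysed conjugate borylation followed by perborate oxidation; the terminal vinyl ketone should react far faster than the hindered, electron-rich 2-alkoxy enone, and the oxidation is done while the C2 oxygen is still protected.

**Step 16**
Reactants: 22 hydroxypropanoyl ketone
Product: 23 (4R,4aS,5R,7S,8S,8aR)-5,8-bis[(tert-butyldimethylsilyl)oxy]-4-{3-[(tert-butyldimethylsilyl)oxy]propanoyl}-2-[(4-methoxybenzyl)oxy]-4,7-dimethyl-4a,5,6,7,8,8a-hexahydronaphthalen-1(4H)-one
Conditions: TBSCl, imidazole, CH2Cl2, rt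
Reagents that add atoms: tert-butyldimethylsilyl chloride, SMILES CC(C)(C)[Si](C)(C)Cl
Why: Silylation of the primary alcohol, so that it cannot compete in the Mitsunobu reaction of step 19.

**Step 17**
Reactants: 23 tris(silyl) PMB enol ether
Product: 24 (4R,4aS,5R,7S,8S,8aR)-5,8-bis[(tert-butyldimethylsilyl)oxy]-4-{3-[(tert-butyldimethylsilyl)oxy]propanoyl}-2-hydroxy-4,7-dimethyl-4a,5,6,7,8,8a-hexahydronaphthalen-1(4H)-one (diosphenol)
Conditions: H2 (1 atm), Pd/C, EtOAc, rt, stopped after one equivalent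
Reagents that add atoms: none
Why: Hydrogenolysis of a benzylic C–O bond whose oxygen is phenol-like (an enol); it should be faster than reduction of the hindered enol double bond, and silyl ethers are stable in ethyl acetate.

**Step 18**
Reactants: 25 racemic (E)-oct-2-en-4-ol
Product: 26 (2E,4R)-oct-2-en-4-ol
Conditions: Ti(OiPr)4, L-(+)-DIPT, t-BuOOH (0.6 equiv), 4 Å MS, CH2Cl2, −20 °C
Reagents that add atoms: none
Why: Sharpless kinetic resolution; with L-(+)-tartrate the (S)-enantiomer of an (E)-secondary allylic alcohol should be epoxidised much faster, leaving the (R)-alcohol.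

**Step 19**
Reactants: 24 diosphenol; 26 (2E,4R)-oct-2-en-4-ol
Product: 27 (4R,4aS,5R,7S,8S,8aR)-5,8-bis[(tert-butyldimethylsilyl)oxy]-4-{3-[(tert-butyldimethylsilyl)oxy]propanoyl}-4,7-dimethyl-2-{[(2E,4S)-oct-2-en-4-yl]oxy}-4a,5,6,7,8,8a-hexahydronaphthalen-1(4H)-one
Conditions: PPh3, DIAD, toluene, 0 °C → rt
Reagents that add atoms: none
Why: Mitsunobu etherification; the acidic enol OH (pKa about 10) is a competent pronucleophile and SN2 displacement with inversion should give the (S)-allyl enol ether.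

**Step 20**
Reactants: 27 allyl enol ether
Product: 29 (4R,4aS,5R,7S,8S,8aR)-5,8-bis[(tert-butyldimethylsilyl)oxy]-4-{3-[(tert-butyldimethylsilyl)oxy]propanoyl}-2-hydroxy-4,7-dimethyl-3-[(2R,3E)-oct-3-en-2-yl]-4a,5,6,7,8,8a-hexahydronaphthalen-1(4H)-one, via 1,2-diketone 28 (not isolated)
Conditions: Ho(fod)3 (10 mol %), CHCl3, 60 °C
Reagents that add atoms: none
Why: Claisen rearrangement of a diosphenol allyl ether (lanthanide-catalysed variant); the shift is suprafacial on the allyl unit, so with the butyl group outside (E-alkene formed) the (S)-carbinol centre should be transferred to (R)-C1′ whichever face of C3 reacts, and the diketone enolises to the C2=C3 diosphenol.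

**Step 21**
Reactants: 29 octenyl diosphenol
Product: 30 (4R,4aS,5R,7S,8S,8aR)-5,8-bis[(tert-butyldimethylsilyl)oxy]-4-{3-[(tert-butyldimethylsilyl)oxy]propanoyl}-2-hydroxy-4,7-dimethyl-3-[(2R)-octan-2-yl]-4a,5,6,7,8,8a-hexahydronaphthalen-1(4H)-one
Conditions: H2 (1 atm), Pd/C, EtOAc, rt
Reagents that add atoms: none
Why: Catalytic hydrogenation of the unhindered disubstituted alkene; the tetrasubstituted enol double bond and the ketones should not be reduced, and C1′ is not touched.

**Step 22**
Reactants: 30 tris(silyl) ether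
Product: 31 (4R,4aS,5R,7S,8S,8aR)-2,5,8-trihydroxy-4-(3-hydroxypropanoyl)-4,7-dimethyl-3-[(2R)-octan-2-yl]-4a,5,6,7,8,8a-hexahydronaphthalen-1(4H)-one (target, CNP0234794.3)
Conditions: HF·pyridine, pyridine/THF, 0 °C → rt
Reagents that add atoms: none
Why: Acidic fluoride desilylation removes all three silyl ethers without the base that would cause retro-aldol cleavage or dehydration of the two β-hydroxy ketones.

**Compound list**
1 | 4,4-dimethoxycyclohexa-2,5-dien-1-one | COC1(OC)C=CC(=O)C=C1 | starting material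
2 | (5S)-4,4-dimethoxy-5-methylcyclohex-2-en-1-one | O=C1C=CC(OC)(OC)[C@@H](C)C1 | intermediate
3 | (1R,5S)-4,4-dimethoxy-5-methylcyclohex-2-en-1-ol | O[C@H]1C=CC(OC)(OC)[C@@H](C)C1 | intermediate
4 | tert-butyl{[(1R,5S)-4,4-dimethoxy-5-methylcyclohex-2-en-1-yl]oxy}dimethylsilane | CC(C)(C)[Si](C)(C)O[C@H]1C=CC(OC)(OC)[C@@H](C)C1 | intermediate
5 | (4R,6S)-4-[(tert-butyldimethylsilyl)oxy]-6-methylcyclohex-2-en-1-one | CC(C)(C)[Si](C)(C)O[C@H]1C=CC(=O)[C@@H](C)C1 | intermediate
6 | (4R,6S)-4-[(tert-butyldimethylsilyl)oxy]-2-iodo-6-methylcyclohex-2-en-1-one | CC(C)(C)[Si](C)(C)O[C@H]1C=C(I)C(=O)[C@@H](C)C1 | intermediate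
7 | (1R,4R,6S)-4-[(tert-butyldimethylsilyl)oxy]-2-iodo-6-methylcyclohex-2-en-1-ol | CC(C)(C)[Si](C)(C)O[C@H]1C=C(I)[C@H](O)[C@@H](C)C1 | intermediate
8 | (1S,4R,6S)-4-[(tert-butyldimethylsilyl)oxy]-2-iodo-6-methylcyclohex-2-en-1-yl 4-nitrobenzoate | CC(C)(C)[Si](C)(C)O[C@H]1C=C(I)[C@@H](OC(=O)c2ccc(cc2)[N+](=O)[O-])[C@@H](C)C1 | intermediate
9 | (1S,4R,6S)-4-[(tert-butyldimethylsilyl)oxy]-2-iodo-6-methylcyclohex-2-en-1-ol | CC(C)(C)[Si](C)(C)O[C@H]1C=C(I)[C@@H](O)[C@@H](C)C1 | intermediate
10 | (3R,5S,6S)-3,6-bis[(tert-butyldimethylsilyl)oxy]-1-iodo-5-methylcyclohex-1-ene | CC(C)(C)[Si](C)(C)O[C@H]1C=C(I)[C@@H](O[Si](C)(C)C(C)(C)C)[C@@H](C)C1 | intermediate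
11 | 2-chloro-N-methoxy-N-methylacetamide | CON(C)C(=O)CCl | starting material
12 | 4-methoxybenzyl alcohol | COc1ccc(CO)cc1 | starting material
13 | N-methoxy-2-[(4-methoxybenzyl)oxy]-N-methylacetamide | CON(C)C(=O)COCc1ccc(OC)cc1 | intermediate
14 | 1-[(3R,5S,6S)-3,6-bis[(tert-butyldimethylsilyl)oxy]-5-methylcyclohex-1-en-1-yl]-2-[(4-methoxybenzyl)oxy]ethan-1-one | O=C(COCc1ccc(OC)cc1)C2=C[C@H](O[Si](C)(C)C(C)(C)C)C[C@H](C)[C@@H]2O[Si](C)(C)C(C)(C)C | intermediate (key-step precursor)
15 | S-ethyl propanethioate | CCC(=O)SCC | starting material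
16 | ethyl formate | CCOC=O | starting material
17 | S-ethyl 2-methyl-3-oxopropanethioate (Z-enol form) | O/C=C(/C)C(=O)SCC | intermediate (key-step precursor)
18 | keto-aldehyde Michael adduct (C4–C4a formed, ring A open; centres as in 19) | COc1ccc(COCC(=O)[C@H]2[C@@H](O[Si](C)(C)C(C)(C)C)[C@@H](C)C[C@@H](O[Si](C)(C)C(C)(C)C)[C@@H]2[C@@](C=O)(C)C(=O)SCC)cc1 | intermediate (not isolated)
19 | S-ethyl (4R,4aS,5R,7S,8S,8aR)-5,8-bis[(tert-butyldimethylsilyl)oxy]-2-[(4-methoxybenzyl)oxy]-4,7-dimethyl-1-oxo-1,4,4a,5,6,7,8,8a-octahydronaphthalene-4-carbothioate | C1=C(OCc3ccc(OC)cc3)C(=O)[C@H]2[C@@H](O[Si](C)(C)C(C)(C)C)[C@@H](C)C[C@@H](O[Si](C)(C)C(C)(C)C)[C@@H]2[C@@]1(C)C(=O)SCC | intermediate (key-step product)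
20 | 4-acryloyl decalin enone (vinyl ketone) | C1=C(OCc3ccc(OC)cc3)C(=O)[C@H]2[C@@H](O[Si](C)(C)C(C)(C)C)[C@@H](C)C[C@@H](O[Si](C)(C)C(C)(C)C)[C@@H]2[C@@]1(C)C(=O)C=C | intermediate
21 | 4-[3-(pinacolboryl)propanoyl] decalin enone | C1=C(OCc3ccc(OC)cc3)C(=O)[C@H]2[C@@H](O[Si](C)(C)C(C)(C)C)[C@@H](C)C[C@@H](O[Si](C)(C)C(C)(C)C)[C@@H]2[C@@]1(C)C(=O)CCB4OC(C)(C)C(C)(C)O4 | intermediate (not isolated)
22 | 4-(3-hydroxypropanoyl) decalin enone | C1=C(OCc3ccc(OC)cc3)C(=O)[C@H]2[C@@H](O[Si](C)(C)C(C)(C)C)[C@@H](C)C[C@@H](O[Si](C)(C)C(C)(C)C)[C@@H]2[C@@]1(C)C(=O)CCO | intermediate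
23 | 4-{3-[(tert-butyldimethylsilyl)oxy]propanoyl} PMB enol ether | C1=C(OCc3ccc(OC)cc3)C(=O)[C@H]2[C@@H](O[Si](C)(C)C(C)(C)C)[C@@H](C)C[C@@H](O[Si](C)(C)C(C)(C)C)[C@@H]2[C@@]1(C)C(=O)CCO[Si](C)(C)C(C)(C)C | intermediate
24 | 2-hydroxy enone (diosphenol), C3 unsubstituted | C1=C(O)C(=O)[C@H]2[C@@H](O[Si](C)(C)C(C)(C)C)[C@@H](C)C[C@@H](O[Si](C)(C)C(C)(C)C)[C@@H]2[C@@]1(C)C(=O)CCO[Si](C)(C)C(C)(C)C | intermediate
25 | racemic (E)-oct-2-en-4-ol | C/C=C/C(O)CCCC | starting material
26 | (2E,4R)-oct-2-en-4-ol | C/C=C/[C@H](O)CCCC | intermediate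
27 | 2-{[(2E,4S)-oct-2-en-4-yl]oxy} enone | C1=C(O[C@@H](CCCC)/C=C/C)C(=O)[C@H]2[C@@H](O[Si](C)(C)C(C)(C)C)[C@@H](C)C[C@@H](O[Si](C)(C)C(C)(C)C)[C@@H]2[C@@]1(C)C(=O)CCO[Si](C)(C)C(C)(C)C | intermediate
28 | 3-[(2R,3E)-oct-3-en-2-yl]-1,2-diketone (C3 configuration not fixed) | CCCC/C=C/[C@@H](C)C1C(=O)C(=O)[C@H]2[C@@H](O[Si](C)(C)C(C)(C)C)[C@@H](C)C[C@@H](O[Si](C)(C)C(C)(C)C)[C@@H]2[C@@]1(C)C(=O)CCO[Si](C)(C)C(C)(C)C | intermediate (not isolated)
29 | 2-hydroxy-3-[(2R,3E)-oct-3-en-2-yl] enone | CCCC/C=C/[C@@H](C)C1=C(O)C(=O)[C@H]2[C@@H](O[Si](C)(C)C(C)(C)C)[C@@H](C)C[C@@H](O[Si](C)(C)C(C)(C)C)[C@@H]2[C@@]1(C)C(=O)CCO[Si](C)(C)C(C)(C)C | intermediate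
30 | 2-hydroxy-3-[(2R)-octan-2-yl] enone, tris(silyl) ether | CCCCCC[C@@H](C)C1=C(O)C(=O)[C@H]2[C@@H](O[Si](C)(C)C(C)(C)C)[C@@H](C)C[C@@H](O[Si](C)(C)C(C)(C)C)[C@@H]2[C@@]1(C)C(=O)CCO[Si](C)(C)C(C)(C)C | intermediate
31 | (4R,4aS,5R,7S,8S,8aR)-2,5,8-trihydroxy-4-(3-hydroxypropanoyl)-4,7-dimethyl-3-[(2R)-octan-2-yl]-4a,5,6,7,8,8a-hexahydronaphthalen-1(4H)-one | CCCCCC[C@@H](C)C1=C(O)C(=O)[C@H]2[C@@H](O)[C@@H](C)C[C@@H](O)[C@@H]2[C@@]1(C)C(=O)CCO | target

**Step count**
Total: 22 steps. Longest linear sequence: 19 steps (1–9, 11, 13–17, 19–22).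

**Steps most likely to fail**

1. Step 13 (Proposed new method). The conjugate addition to the α,β-disubstituted enone may be slow and reversible. The catalyst and the substrate may be mismatched, so the enolate face at C4 is poorly selected. The amine may cleave the formyl group from the adduct (retro-Claisen), or the C8 silyloxy group may be lost from the C8a enolate.
Fallback (known chemistry), setting out from 14: base-catalysed (DBU, cat., THF) Michael addition of the more acidic malonate-type donor S,S′-diethyl 2-methylpropanebis(thioate) F1 (made from methylmalonyl dichloride and ethanethiol with pyridine) should give the bis(thioester) adduct F2, with C4a again set by the substrate. Fukuyama reduction (Et3SiH, Pd/C, acetone) of one thioester then gives keto-aldehyde 18, where the route is rejoined and closed to 19 with pyrrolidinium acetate. The cost is that C4 is then set by selection between two diastereotopic thioesters, so the C4 epimer would have to be separated.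

2. Step 19. The activated secondary allylic alcohol may react by SN2′ attack or ionise, giving the regioisomeric ether and eroding the configuration, or the enolate may alkylate at carbon.
Fallback, setting out from 24: O-alkylation with (E)-1-bromobut-2-ene (K2CO3, acetone) gives the (E)-but-2-enyl enol ether F3. Claisen rearrangement gives the 3-[(2R)-but-3-en-2-yl] diosphenol F4. Cross-metathesis with hex-1-ene (second-generation Grubbs catalyst, (H2IMes)(PCy3)Cl2Ru=CHPh, CH2Cl2, 40 °C) gives 29 together with its Z isomer, both of which are reduced in step 21; the route is rejoined at 29. Here C1′ rests on the face of C3 and the chair or boat preference of the rearrangement, and the (Z)-bromide would be used if the sense is opposite.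

3. Step 14. Transmetalation of the alkenylzinc to the acylpalladium at the neopentyl centre may be slow, leading to decarbonylation or recovered thioester.
Fallback, setting out from 19: Fukuyama reduction (Et3SiH, Pd/C, acetone), in which the acylpalladium is intercepted by hydride, gives the C4 aldehyde F5. Vinylmagnesium bromide (THF, −78 °C; the aldehyde should react ahead of the hindered C1 ketone) gives the allylic alcohol F6 as a C9 epimer mixture. Dess–Martin periodinane oxidation gives 20, where the route is rejoined.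

**Further compounds**
F1 | step 13 | S,S′-diethyl 2-methylpropanebis(thioate) | CCSC(=O)C(C)C(=O)SCC
F2 | step 13 | bis(thioester) Michael adduct of 14 | COc1ccc(COCC(=O)[C@H]2[C@@H](O[Si](C)(C)C(C)(C)C)[C@@H](C)C[C@@H](O[Si](C)(C)C(C)(C)C)[C@@H]2C(C)(C(=O)SCC)C(=O)SCC)cc1
F3 | step 19 | 2-[(E)-but-2-enyloxy] enone | C1=C(OC/C=C/C)C(=O)[C@H]2[C@@H](O[Si](C)(C)C(C)(C)C)[C@@H](C)C[C@@H](O[Si](C)(C)C(C)(C)C)[C@@H]2[C@@]1(C)C(=O)CCO[Si](C)(C)C(C)(C)C
F4 | step 19 | 3-[(2R)-but-3-en-2-yl]-2-hydroxy enone | C=C[C@@H](C)C1=C(O)C(=O)[C@H]2[C@@H](O[Si](C)(C)C(C)(C)C)[C@@H](C)C[C@@H](O[Si](C)(C)C(C)(C)C)[C@@H]2[C@@]1(C)C(=O)CCO[Si](C)(C)C(C)(C)C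
F5 | step 14 | C4 aldehyde | C1=C(OCc3ccc(OC)cc3)C(=O)[C@H]2[C@@H](O[Si](C)(C)C(C)(C)C)[C@@H](C)C[C@@H](O[Si](C)(C)C(C)(C)C)[C@@H]2[C@@]1(C)C=O
F6 | step 14 | C4 1-hydroxyprop-2-enyl compound (C9 epimers) | C1=C(OCc3ccc(OC)cc3)C(=O)[C@H]2[C@@H](O[Si](C)(C)C(C)(C)C)[C@@H](C)C[C@@H](O[Si](C)(C)C(C)(C)C)[C@@H]2[C@@]1(C)C(O)C=C
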